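The crowded C8–C8 axis is never made by joining two arenes. Ring A of unit 2 (the apigenin half) is dismantled instead, and unit 1 (the acacetin half) stays whole. The feature exploited is the 5,7-dioxygenated ring A of unit 2. C5–C6–C7 is a β-keto-acid chain, C8 enters as the sp3 benzylic carbon on C8 of unit 1, and C8a=C4a is the enol-ether bond of a preformed 4-pyranone (ring C). The precursor is a tert-butyl β-keto ester whose C8–H carries both the flavon-8-yl and the 6-aryl-4-pyranon-2-yl groups. On heating it should give an acylketene that forms C5–C4a, delivering ring A, both phenols and the axis at once.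

Key step: step 10

Assumption: the target is drawn without an axial descriptor, so the C8–C8 axis is made as the racemate.

Numbering: unit 1 is the flavone with the 4-methoxyphenyl ring and unit 2 the flavone with the 4-hydroxyphenyl ring. Unqualified labels (O1, C2–C8a) refer to unit 2 in flavone numbering, also in its open-chain and pyranone precursors.

Design remarks:
- **Atom balance.** 19 (C56H48O11) minus tert-butanol equals 23 (C52H38O10). 23 with hydrogen in place of its three benzyl groups equals 24 (C31H20O10). The structures of 19 and 23 are therefore consistent.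
- **No direct malonylation at C8.** The CH2 of an activated malonic half ester, and the acylation product itself, are far more acidic than the C8 methylene and would only protonate the C8 carbanion. C7 is therefore brought in as CO2, and C6–C5 by a decarboxylative Claisen reaction.
- **Origin of the two-carbon arm on unit 1.** It comes from a regiochemically defined 8-iodide, which also serves as the exit point if the key step fails.

Step 1
Reactants: 1 acacetin
Product: 2 5,7-bis(benzyloxy)-4'-methoxyflavone
Conditions: BnBr, K2CO3, DMF, 80 °C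
Reagents that add atoms: benzyl bromide, BrCc1ccccc1
Why: Williamson etherification in which carbonate in hot DMF ionises the acidic 7-OH at once and, with excess halide and heat, also the chelated 5-OH, so both phenols that would quench later bases or trap the ketene should be capped by groups removable by hydrogenolysis while the 4'-methyl ether stays.

Step 2
Reactants: 2 5,7-bis(benzyloxy)-4'-methoxyflavone
Product: 3 5,7-bis(benzyloxy)-8-iodo-4'-methoxyflavone
Conditions: NIS, TFA (cat.), MeCN–CH2Cl2, 0 °C to rt, dark
Reagents that add atoms: N-iodosuccinimide, O=C1CCC(=O)N1I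
Why: Electrophilic aromatic iodination in which the fully alkylated ring A is by far the most electron-rich arene and C8, para to O5, should be attacked in preference to C6, which is wedged between two benzyloxy groups, the usual outcome for 5,7-dialkoxyflavones.

Step 3
Reactants: 3 5,7-bis(benzyloxy)-8-iodo-4'-methoxyflavone; 4 (2-ethoxy-2-oxoethyl)zinc bromide, BrZnCH2CO2Et (commercial solution)
Product: 5 ethyl [5,7-bis(benzyloxy)-4'-methoxyflavon-8-yl]acetate
Conditions: Pd2(dba)3 (cat.), XPhos (cat.), THF, 60 °C
Reagents that add atoms: none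
Why: Negishi-type coupling of a Reformatsky reagent (palladium-catalysed α-arylation of a zinc ester enolate), in which the almost neutral zinc enolate leaves the chromone carbonyl alone and a bulky biaryl phosphine on zerovalent palladium should cope with the doubly ortho-flanked iodide.

Step 4
Reactants: 5 ethyl [5,7-bis(benzyloxy)-4'-methoxyflavon-8-yl]acetate
Product: 6 [5,7-bis(benzyloxy)-4'-methoxyflavon-8-yl]acetic acid
Conditions: LiOH, THF–MeOH–H2O, rt; then dilute HCl
Reagents that add atoms: lithium hydroxide, [Li+].[OH-]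
Why: Saponification of an unhindered primary ester at room temperature, conditions under which benzyl ethers are inert and a 5,7-dialkoxyflavone should not ring-open.

Step 5
Reactants: 7 4'-benzyloxyacetophenone; 8 ethyl acetate
Product: 9 1-(4-benzyloxyphenyl)butane-1,3-dione
Conditions: NaH, THF, 0 °C to reflux; then dilute HCl
Reagents that add atoms: none
Why: Crossed Claisen condensation in which the methyl ketone enolate attacks ethyl acetate and the irreversible deprotonation of the β-diketone pulls the equilibrium to 9.

Step 6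
Reactants: 9 1-(4-benzyloxyphenyl)butane-1,3-dione
Product: 10 (1Z)-1-(4-benzyloxyphenyl)-1,3-bis(trimethylsilyloxy)buta-1,3-diene
Conditions: TMSOTf, Et3N, Et2O, 0 °C to rt; used at once
Reagents that add atoms: trimethylsilyl trifluoromethanesulfonate, C[Si](C)(C)OS(=O)(=O)C(F)(F)F
Why: Double soft enolisation–silylation in which silyl triflate and amine first cap the chelated enol and then enolise the acetyl group towards its methyl carbon, which should give the 1,3-bis(silyloxy)diene, a neutral equivalent of the diketone dianion whose enol-ether geometry is lost in step 7.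

Step 7
Reactants: 6 [5,7-bis(benzyloxy)-4'-methoxyflavon-8-yl]acetic acid; 10 (1Z)-1-(4-benzyloxyphenyl)-1,3-bis(trimethylsilyloxy)buta-1,3-diene
Product: 13 8-{[6-(4-benzyloxyphenyl)-4-oxo-4H-pyran-2-yl]methyl}-5,7-bis(benzyloxy)-4'-methoxyflavone, via acid chloride 11 (not isolated), via triketone 12 (not isolated)
Conditions: (COCl)2, DMF (cat.), CH2Cl2, 0 °C to rt, evaporate; 10, CH2Cl2, −78 to 20 °C; then TFA, rt
Reagents that add atoms: none
Why: Acylation of a 1,3-bis(silyl enol ether) by an acid chloride at its terminal carbon, run without base or Lewis acid so that neither the acidic benzylic CH2 nor the chromone is touched, should give the 1,3,5-triketone 12, whose acid-catalysed cyclodehydration is the classical 4-pyranone synthesis and has only one possible outcome.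

Step 8
Reactants: 13 8-{[6-(4-benzyloxyphenyl)-4-oxo-4H-pyran-2-yl]methyl}-5,7-bis(benzyloxy)-4'-methoxyflavone; 14 carbon dioxide
Product: 16 2-[5,7-bis(benzyloxy)-4'-methoxyflavon-8-yl]-2-[6-(4-benzyloxyphenyl)-4-oxo-4H-pyran-2-yl]acetic acid (racemic), via lithium dienolate 15 (not isolated)
Conditions: LiN(SiMe3)2, THF, −78 °C; CO2, −78 to −20 °C; cold dilute HCl, no heating
Reagents that add atoms: none
Why: Side-chain metalation and carboxylation of a 2-alkyl-4-pyranone, in which the benzylic and vinylogously activated C8 methylene is the only site the hindered amide can deprotonate, the dienolate reacts at its exocyclic carbon so that the pyranone is restored, the carboxylate formed is too weak an acid to quench unreacted anion, and C8 arises as a racemic, enolisable centre that is erased in step 10.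

Step 9
Reactants: 16 2-[5,7-bis(benzyloxy)-4'-methoxyflavon-8-yl]-2-[6-(4-benzyloxyphenyl)-4-oxo-4H-pyran-2-yl]acetic acid; 17 mono-tert-butyl malonate
Product: 19 tert-butyl 4-[5,7-bis(benzyloxy)-4'-methoxyflavon-8-yl]-4-[6-(4-benzyloxyphenyl)-4-oxo-4H-pyran-2-yl]-3-oxobutanoate (racemic and enolisable at C8), via acyl imidazolide 18 (not isolated)
Conditions: CDI, THF, 0 °C to rt; then Mg(O2CCH2CO2tBu)2 [from 17 and Mg(OEt)2, THF], rt; cold dilute HCl
Reagents that add atoms: none
Why: Masamune–Brooks decarboxylative Claisen condensation, in which the acyl imidazolide is attacked by the chelated magnesium malonate enolate under almost neutral conditions at room temperature, loss of CO2 gives the β-keto ester directly (a reaction that tolerates acyl donors of malonate-like acidity), and the labile C8 centre stays racemic.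

Step 10
Reactants: 19 tert-butyl 4-[5,7-bis(benzyloxy)-4'-methoxyflavon-8-yl]-4-[6-(4-benzyloxyphenyl)-4-oxo-4H-pyran-2-yl]-3-oxobutanoate
Product: 23 5,7-bis(benzyloxy)-8-[2-(4-benzyloxyphenyl)-5,7-dihydroxy-4-oxo-4H-chromen-8-yl]-4'-methoxyflavone (racemic axis), via acylketene 20 (not isolated), via dienylketene enol 21 (not isolated), via cyclohexadienone 22 (not isolated)
Conditions: PhMe (high dilution), reflux with slow distillation of tBuOH, Ar, base-washed glassware (o-xylene, 140 °C, if slow)
Reagents that add atoms: none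
Why: Proposed new method: at reflux the chelated enol of 19 should expel tert-butanol to give acylketene 20 (O=C5=C6H–C7=O), and a proton shift to O7 from the C8–H, which is flanked by the ketone, the aryl group and the vinylogous ester, gives enol 21, a dienylketene whose triene C5=C6–C7=C8–C8a=C4a ends in the enol-ether double bond of the pyranone. Ring A, a six-membered carbocycle, is closed by a thermally allowed disrotatory six-electron electrocyclisation that joins C5 to C4a (polarity-matched, since C4a is the nucleophilic α-carbon of a vinylogous ester and C5 the ketene carbon) and gives cyclohexadienone 22, after which migration of the C4a proton to O5 aromatises the ring to the 5,7-diol 23 and removes any way back. The closest known reactions are the thermolysis of tert-butyl β-keto esters or dioxinones to acylketenes in resorcylate synthesis and the dienylketene closure that ends a Danheiser benzannulation, which also accepts aryl and heteroaryl double bonds as the terminus; a 4-pyranone double bond has not been tried in that role. No stereocentre is created: the racemic C8 centre of 19 becomes sp2, the C4a centre of 22 is transient, and the C8–C8 axis emerges without bias as the racemate only when the ring aromatises, so the tetra-ortho crowding is paid for by aromatisation instead of by a coupling transition state between two arenes. The selectivity required is chemoselectivity of the ketene: with O1 tied into the pyranone no enol oxygen can reach C5, which rules out 2-pyranone formation and fixes the 8-linked instead of the 6-linked flavone, both ortho positions of unit 1 are substituted, and C4a is the only carbon nucleophile that can reach C5 through a six-membered transition state. Return of tert-butanol or O-acylation by product phenols only regenerates acylketene precursors, while high dilution and acid-free glassware should hold back ketene dimerisation and loss of isobutene.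

Step 11
Reactants: 23 5,7-bis(benzyloxy)-8-[2-(4-benzyloxyphenyl)-5,7-dihydroxy-4-oxo-4H-chromen-8-yl]-4'-methoxyflavone
Product: 24 4'-O-methylcupressuflavone (CNP0322111.0, racemic axis)
Conditions: H2 (1 atm), Pd/C, THF–MeOH, rt
Reagents that add atoms: none
Why: Catalytic hydrogenolysis, in which the three O-benzyl bonds should be cleaved under a balloon of hydrogen whereas the aryl methyl ether and the conjugated C2=C3 bonds of both flavones are not reduced under these mild conditions.

Compound list
1 | acacetin (5,7-dihydroxy-4'-methoxyflavone) | COc1ccc(cc1)-c1cc(=O)c2c(O)cc(O)cc2o1 | starting material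
2 | 5,7-bis(benzyloxy)-4'-methoxyflavone | COc1ccc(cc1)-c1cc(=O)c2c(OCc3ccccc3)cc(OCc3ccccc3)cc2o1 | intermediate
3 | 5,7-bis(benzyloxy)-8-iodo-4'-methoxyflavone | COc1ccc(cc1)-c1cc(=O)c2c(OCc3ccccc3)cc(OCc3ccccc3)c(I)c2o1 | intermediate
4 | (2-ethoxy-2-oxoethyl)zinc bromide | CCOC(=O)C[Zn]Br | starting material
5 | ethyl [5,7-bis(benzyloxy)-4'-methoxyflavon-8-yl]acetate | COc1ccc(cc1)-c1cc(=O)c2c(OCc3ccccc3)cc(OCc3ccccc3)c(CC(=O)OCC)c2o1 | intermediate
6 | [5,7-bis(benzyloxy)-4'-methoxyflavon-8-yl]acetic acid | COc1ccc(cc1)-c1cc(=O)c2c(OCc3ccccc3)cc(OCc3ccccc3)c(CC(=O)O)c2o1 | intermediate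
7 | 4'-benzyloxyacetophenone | CC(=O)c1ccc(OCc2ccccc2)cc1 | starting material
8 | ethyl acetate | CCOC(C)=O | starting material
9 | 1-(4-benzyloxyphenyl)butane-1,3-dione | CC(=O)CC(=O)c1ccc(OCc2ccccc2)cc1 | intermediate
10 | (1Z)-1-(4-benzyloxyphenyl)-1,3-bis(trimethylsilyloxy)buta-1,3-diene | C=C(O[Si](C)(C)C)/C=C(\O[Si](C)(C)C)c1ccc(OCc2ccccc2)cc1 | intermediate
11 | [5,7-bis(benzyloxy)-4'-methoxyflavon-8-yl]acetyl chloride | COc1ccc(cc1)-c1cc(=O)c2c(OCc3ccccc3)cc(OCc3ccccc3)c(CC(=O)Cl)c2o1 | intermediate
12 | 1-(4-benzyloxyphenyl)-6-[5,7-bis(benzyloxy)-4'-methoxyflavon-8-yl]hexane-1,3,5-trione | COc1ccc(cc1)-c1cc(=O)c2c(OCc3ccccc3)cc(OCc3ccccc3)c(CC(=O)CC(=O)CC(=O)c3ccc(OCc4ccccc4)cc3)c2o1 | intermediate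
13 | 8-{[6-(4-benzyloxyphenyl)-4-oxo-4H-pyran-2-yl]methyl}-5,7-bis(benzyloxy)-4'-methoxyflavone | COc1ccc(cc1)-c1cc(=O)c2c(OCc3ccccc3)cc(OCc3ccccc3)c(Cc3cc(=O)cc(-c4ccc(OCc5ccccc5)cc4)o3)c2o1 | intermediate
14 | carbon dioxide | O=C=O | starting material
15 | lithium dienolate of 13 (exocyclic C8=C8a, lithium on the C4 oxygen) | [Li+].COc1ccc(cc1)-c1cc(=O)c2c(OCc3ccccc3)cc(OCc3ccccc3)c(C=C3C=C([O-])C=C(O3)c3ccc(OCc4ccccc4)cc3)c2o1 | intermediate
16 | 2-[5,7-bis(benzyloxy)-4'-methoxyflavon-8-yl]-2-[6-(4-benzyloxyphenyl)-4-oxo-4H-pyran-2-yl]acetic acid (racemic) | COc1ccc(cc1)-c1cc(=O)c2c(OCc3ccccc3)cc(OCc3ccccc3)c(C(C(=O)O)c3cc(=O)cc(-c4ccc(OCc5ccccc5)cc4)o3)c2o1 | intermediate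
17 | mono-tert-butyl malonate | CC(C)(C)OC(=O)CC(=O)O | starting material
18 | acyl imidazolide of 16 (racemic) | COc1ccc(cc1)-c1cc(=O)c2c(OCc3ccccc3)cc(OCc3ccccc3)c(C(C(=O)n3ccnc3)c3cc(=O)cc(-c4ccc(OCc5ccccc5)cc4)o3)c2o1 | intermediate
19 | tert-butyl 4-[5,7-bis(benzyloxy)-4'-methoxyflavon-8-yl]-4-[6-(4-benzyloxyphenyl)-4-oxo-4H-pyran-2-yl]-3-oxobutanoate (racemic, enolisable) | COc1ccc(cc1)-c1cc(=O)c2c(OCc3ccccc3)cc(OCc3ccccc3)c(C(C(=O)CC(=O)OC(C)(C)C)c3cc(=O)cc(-c4ccc(OCc5ccccc5)cc4)o3)c2o1 | intermediate
20 | acylketene from 19 (O=C5=C6H–C7(=O)–C8H) | COc1ccc(cc1)-c1cc(=O)c2c(OCc3ccccc3)cc(OCc3ccccc3)c(C(C(=O)C=C=O)c3cc(=O)cc(-c4ccc(OCc5ccccc5)cc4)o3)c2o1 | intermediate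
21 | dienylketene, (E)-C7 enol of 20 (ketene arm cis to the pyranone) | COc1ccc(cc1)-c1cc(=O)c2c(OCc3ccccc3)cc(OCc3ccccc3)c(/C(=C(\O)C=C=O)c3cc(=O)cc(-c4ccc(OCc5ccccc5)cc4)o3)c2o1 | intermediate
22 | cyclohexadienone (C5=O, sp3 C4a–H, racemic and transient) | COc1ccc(cc1)-c1cc(=O)c2c(OCc3ccccc3)cc(OCc3ccccc3)c(C3=C4OC(=CC(=O)C4C(=O)C=C3O)c3ccc(OCc4ccccc4)cc3)c2o1 | intermediate
23 | 5,7-bis(benzyloxy)-8-[2-(4-benzyloxyphenyl)-5,7-dihydroxy-4-oxo-4H-chromen-8-yl]-4'-methoxyflavone (racemic axis) | COc1ccc(cc1)-c1cc(=O)c2c(OCc3ccccc3)cc(OCc3ccccc3)c(-c3c(O)cc(O)c4c(=O)cc(-c5ccc(OCc6ccccc6)cc5)oc34)c2o1 | intermediate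
24 | 4'-O-methylcupressuflavone (racemic axis) | COc1ccc(-c2cc(=O)c3c(O)cc(O)c(-c4c(O)cc(O)c5c(=O)cc(-c6ccc(O)cc6)oc45)c3o2)cc1 | target

Total step count: 11. Longest linear sequence: 9 steps from acacetin (steps 1–4 and 7–11). The side branch is steps 5 and 6.

Steps most likely to fail

1. **Step 10 (labelled step).**
   - Process at risk: closure onto the pyranone double bond may be slower than dimerisation of the ketene. The tert-butyl ester may also shed isobutene and then CO2, draining material to a methyl ketone.
   - Fallback (known chemistry, arene–arene coupling): it sets out from iodide 3. Commercial apigenin F1 is perbenzylated (BnBr, K2CO3, DMF) to 5,7,4'-tri-O-benzylapigenin F2. This is iodinated at C8 under the conditions of step 2 to 8-iodo-5,7,4'-tri-O-benzylapigenin F3. Miyaura borylation (B2pin2, PdCl2(dppf), KOAc, dioxane) converts F3 into 5,7,4'-tri-O-benzylapigenin-8-boronic acid pinacol ester F4. Suzuki–Miyaura coupling of F4 with 3 (Pd(OAc)2, SPhos, K3PO4, toluene–water, 100 °C), a ligand class known to deliver tetra-ortho-substituted biaryls, should give the pentabenzyl biflavone F5. Hydrogenolysis as in step 11 comes back to the route at target 24.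

2. **Step 9.**
   - Process at risk: decarboxylation of the activated acid back to 13, and slow attack of the bulky magnesium enolate at the crowded acyl carbon.
   - Fallback (avoids the free acid altogether): it sets out from pyranone 13. Its lithium dienolate 15 is added to N-methoxy-N-methylacetamide. The chelated tetrahedral adduct survives until work-up, so no acidic product forms in the flask, and this should give 1-[5,7-bis(benzyloxy)-4'-methoxyflavon-8-yl]-1-[6-(4-benzyloxyphenyl)-4-oxo-4H-pyran-2-yl]propan-2-one F6. Double deprotonation with LiN(iPr)2 (C8–H first, then the methyl group) follows. C-acylation of the more reactive terminal carbanion with di-tert-butyl dicarbonate, the classical dianion logic of β-dicarbonyl chain extension, comes back to the route at β-keto ester 19.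

3. **Step 3.**
   - Process at risk: sluggish coupling at the doubly ortho-flanked iodide, so that protodeiodination and self-condensation of the zinc enolate take over.
   - Fallback (sigmatropic delivery of the carbon arm in place of cross-coupling): it sets out from acacetin 1. Selective O-allylation of the unchelated 7-OH (allyl bromide, K2CO3, acetone) should give 7-O-allylacacetin F7. Aromatic Claisen rearrangement (N,N-diethylaniline, about 200 °C) should give 8-allylacacetin F8, and any 6-allyl isomer is removed at this stage. Benzylation as in step 1 gives 8-allyl-5,7-bis(benzyloxy)-4'-methoxyflavone F9. Lemieux–Johnson cleavage (OsO4 cat., NaIO4, 2,6-lutidine, dioxane–water) gives [5,7-bis(benzyloxy)-4'-methoxyflavon-8-yl]acetaldehyde F10. Pinnick oxidation (NaClO2, NaH2PO4, 2-methyl-2-butene, tBuOH–water) comes back to the route at acid 6.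

Further compounds
F1 | step 10 | apigenin (purchased) | Oc1ccc(cc1)-c1cc(=O)c2c(O)cc(O)cc2o1
F2 | step 10 | 5,7,4'-tri-O-benzylapigenin | O=c1cc(-c2ccc(OCc3ccccc3)cc2)oc2cc(OCc3ccccc3)cc(OCc3ccccc3)c12
F3 | step 10 | 8-iodo-5,7,4'-tri-O-benzylapigenin | O=c1cc(-c2ccc(OCc3ccccc3)cc2)oc2c(I)c(OCc3ccccc3)cc(OCc3ccccc3)c12
F4 | step 10 | 5,7,4'-tri-O-benzylapigenin-8-boronic acid pinacol ester | O=c1cc(-c2ccc(OCc3ccccc3)cc2)oc2c(B3OC(C)(C)C(C)(C)O3)c(OCc3ccccc3)cc(OCc3ccccc3)c12
F5 | step 10 | pentabenzyl biflavone (24 benzylated at all five hydroxyl groups, racemic axis) | COc1ccc(cc1)-c1cc(=O)c2c(OCc3ccccc3)cc(OCc3ccccc3)c(-c3c(OCc4ccccc4)cc(OCc4ccccc4)c4c(=O)cc(-c5ccc(OCc6ccccc6)cc5)oc34)c2o1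
F6 | step 9 | 1-[5,7-bis(benzyloxy)-4'-methoxyflavon-8-yl]-1-[6-(4-benzyloxyphenyl)-4-oxo-4H-pyran-2-yl]propan-2-one (racemic) | COc1ccc(cc1)-c1cc(=O)c2c(OCc3ccccc3)cc(OCc3ccccc3)c(C(C(C)=O)c3cc(=O)cc(-c4ccc(OCc5ccccc5)cc4)o3)c2o1
F7 | step 3 | 7-O-allylacacetin | COc1ccc(cc1)-c1cc(=O)c2c(O)cc(OCC=C)cc2o1
F8 | step 3 | 8-allylacacetin | COc1ccc(cc1)-c1cc(=O)c2c(O)cc(O)c(CC=C)c2o1
F9 | step 3 | 8-allyl-5,7-bis(benzyloxy)-4'-methoxyflavone | COc1ccc(cc1)-c1cc(=O)c2c(OCc3ccccc3)cc(OCc3ccccc3)c(CC=C)c2o1
F10 | step 3 | [5,7-bis(benzyloxy)-4'-methoxyflavon-8-yl]acetaldehyde | COc1ccc(cc1)-c1cc(=O)c2c(OCc3ccccc3)cc(OCc3ccccc3)c(CC=O)c2o1
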